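**Strategy**

Rings A and B carry the head-to-tail isoprenoid imprint (quaternary C4 and C10, C7=C8 alkene, oxygen at C3), so the decalin is unzipped to an acyclic polyene whose C3–C4 unit is a chiral trisubstituted oxirane. One MeAlCl2-triggered cation–olefin cascade forms the C4–C5 and C9–C10 bonds, closes both rings and sets C4, C5, C9 and C10 from the oxirane and the E-alkene geometries; loss of H-7 leaves the C7=C8 alkene, while the ester-conjugated C13=C14 alkene stays inert. The precursor is the silyl ether of a (Z)-allylic-alcohol-derived epoxide of methyl geranylgeranoate, built from methyl farnesoate; C3 is inverted afterwards by oxidation and hydride reduction.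

Key step: step 7

Remark on numbering: atom labels follow labdane numbering (C19 = oxygenated carbon on C4, C20 = methyl on C10, C17 = methyl on C8, C15 = carboxyl carbon). In this numbering the target is (3S,4R,5S,9R,10S,13E), an ent-labdane with axial 3-OAc and axial C19 arm.

Assumption: methyl (2E,6E)-farnesoate is taken as a purchasable compound (it is otherwise two routine steps from (2E,6E)-farnesol).

**Route**

Step 1
Reactants: 1 prop-2-yn-1-ol
Product: 3 (Z)-3-iodo-2-methylprop-2-en-1-ol, via cyclic alkenylmagnesium alkoxide 2 (not isolated)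
Conditions: MeMgBr (2.5 equiv), CuI (10 mol %), THF/Et2O, −10 °C → rt; then iodine, −78 → 0 °C
Reagents that add atoms: methylmagnesium bromide, C[Mg]Br; iodine, [I][I]
Why: Copper-catalysed anti carbomagnesiation of the propargylic alkoxide puts methyl on the internal carbon and magnesium on the terminal carbon inside a five-membered chelate, and iodinolysis with retention should give the Z vinyl iodide (iodine cis to CH2OH).

Step 2
Reactants: 4 methyl (2E,6E)-3,7,11-trimethyldodeca-2,6,10-trienoate (methyl farnesoate)
Product: 6 methyl (2E,6E,10E)-3,7,11-trimethyl-12-oxododeca-2,6,10-trienoate, via 12-hydroxy ester 5 (not isolated)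
Conditions: SeO2 (0.3 equiv), t-BuOOH (3 equiv), salicylic acid (10 mol %), CH2Cl2, 0 °C → rt; filtration, then MnO2 (excess), CH2Cl2, rt
Reagents that add atoms: selenium dioxide, O=[Se]=O; tert-butyl hydroperoxide, CC(C)(C)OO
Why: The ene reaction/[2,3]-sigmatropic shift of the Sharpless allylic oxidation should pick the E-methyl of the most electron-rich terminal trisubstituted alkene, and MnO2 then converges the allylic alcohol (and any aldehyde already formed) on the single E-enal.

Step 3
Reactants: 6 methyl (2E,6E,10E)-3,7,11-trimethyl-12-oxododeca-2,6,10-trienoate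
Product: 7 methyl (2E,6E,10E)-3,7,11-trimethyltrideca-2,6,10,12-tetraenoate
Conditions: Ph3PCH3Br, KN(SiMe3)2, THF, 0 °C; then 6, −78 → 0 °C
Reagents that add atoms: methyltriphenylphosphonium bromide, C[P+](c1ccccc1)(c1ccccc1)c1ccccc1.[Br-]
Why: Wittig methylenation of the enal by the unstabilised ylide is far faster than attack on the hindered conjugated ester and should give the terminal 1,3-diene with the 10E geometry untouched.

Step 4
Reactants: 7 methyl (2E,6E,10E)-3,7,11-trimethyltrideca-2,6,10,12-tetraenoate; 3 (Z)-3-iodo-2-methylprop-2-en-1-ol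
Product: 9 methyl (2E,6E,10E,14Z)-16-hydroxy-3,7,11,15-tetramethylhexadeca-2,6,10,14-tetraenoate, via B-alkyl-9-BBN 8 (not isolated)
Conditions: 9-BBN (1.2 equiv), THF, 0 °C → rt; then 3, PdCl2(dppf) (5 mol %), AsPh3, Cs2CO3, DMF/H2O, rt
Reagents that add atoms: none
Why: 9-BBN should add only to the terminal CH2 of the monosubstituted vinyl group, and the B-alkyl Suzuki–Miyaura coupling transfers the primary alkyl group to the vinyl iodide with retention, which fixes the 14Z geometry (CH2OH cis to the chain).

Step 5
Reactants: 9 methyl (2E,6E,10E,14Z)-16-hydroxy-3,7,11,15-tetramethylhexadeca-2,6,10,14-tetraenoate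
Product: 10 methyl (2E,6E,10E)-13-[(2R,3S)-3-(hydroxymethyl)-3-methyloxiran-2-yl]-3,7,11-trimethyltrideca-2,6,10-trienoate
Conditions: Ti(OiPr)4, L-(+)-diethyl tartrate, t-BuOOH, 4 Å MS, CH2Cl2, −20 °C
Reagents that add atoms: tert-butyl hydroperoxide, CC(C)(C)OO
Why: Katsuki–Sharpless asymmetric epoxidation acts only on the allylic-alcohol alkene, and with L-(+)-tartrate this (Z)-2-methylallylic alcohol should give the oxirane that is R at the CH carbon (future C3) and S at the quaternary carbon (future C4), with CH2OH still cis to the chain.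

Step 6
Reactants: 10 methyl (2E,6E,10E)-13-[(2R,3S)-3-(hydroxymethyl)-3-methyloxiran-2-yl]-3,7,11-trimethyltrideca-2,6,10-trienoate
Product: 11 methyl (2E,6E,10E)-13-[(2R,3S)-3-{[(tert-butyldimethylsilyl)oxy]methyl}-3-methyloxiran-2-yl]-3,7,11-trimethyltrideca-2,6,10-trienoate
Conditions: TBSCl, imidazole, DMF, 0 °C → rt
Reagents that add atoms: tert-butyldimethylsilyl chloride, CC(C)(C)[Si](C)(C)Cl
Why: Standard silylation of the primary alcohol removes the free hydroxyl that would bind the Lewis acid and leaves an ether that does not act as a neighbouring group.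

Step 7
Reactants: 11 methyl (2E,6E,10E)-13-[(2R,3S)-3-{[(tert-butyldimethylsilyl)oxy]methyl}-3-methyloxiran-2-yl]-3,7,11-trimethyltrideca-2,6,10-trienoate
Product: 12 methyl (3R,4R,5S,9R,10S,13E)-19-[(tert-butyldimethylsilyl)oxy]-3-hydroxylabda-7,13-dien-15-oate
Conditions: MeAlCl2 (3 equiv), CH2Cl2, −78 °C; then aq. NaHCO3
Reagents that add atoms: none
Why: MeAlCl2 binds the oxirane oxygen, the tertiary C4–O bond breaks with backside participation of the C5=C10 alkene (C4–C5 bond), the C10 cation is taken by the C8=C9 alkene (C9–C10 bond) and the C8 cation loses the axial H-7 to give the C7=C8 alkene, the released proton being consumed by the Al–CH3 bond. The closest known reaction type is the Lewis-acid-promoted, oxirane-initiated polyene (cation–olefin) cyclization. Ring A closes by a 6-endo-trig attack of the alkene with endo opening of the oxirane (both oxirane carbons end in the ring) and ring B by a 6-endo-trig attack, both through a chair–chair fold. C3 is carried over from the oxirane and sits equatorial, which allows only one fold and so fixes the absolute sense; C4 is set by inversion, the CH2OTBS group that was cis to the chain becoming axial; C5 and C10 (trans ring fusion) follow from anti addition across the E C5=C10 alkene, and C9 (H axial, side chain equatorial) from anti addition across the E C8=C9 alkene. The step needs opening at C4 and not at C3 (tertiary against secondary carbon), a stop after two rings (the C13=C14 alkene is conjugated to the Lewis-acid-bound ester and is not nucleophilic) and Zaitsev loss of H-7, which should be the main but perhaps not the only mode of termination.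

Step 8
Reactants: 12 methyl (3R,4R,5S,9R,10S,13E)-19-[(tert-butyldimethylsilyl)oxy]-3-hydroxylabda-7,13-dien-15-oate
Product: 13 methyl (4R,5S,9R,10S,13E)-19-[(tert-butyldimethylsilyl)oxy]-3-oxolabda-7,13-dien-15-oate
Conditions: Dess–Martin periodinane, NaHCO3, CH2Cl2, 0 °C → rt
Reagents that add atoms: none
Why: Dess–Martin oxidation of the equatorial secondary alcohol is mild and nearly neutral, so the silyl ether, the trisubstituted alkene and the quaternary C4 next to the new ketone should be unaffected.

Step 9
Reactants: 13 methyl (4R,5S,9R,10S,13E)-19-[(tert-butyldimethylsilyl)oxy]-3-oxolabda-7,13-dien-15-oate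
Product: 14 methyl (3S,4R,5S,9R,10S,13E)-19-[(tert-butyldimethylsilyl)oxy]-3-hydroxylabda-7,13-dien-15-oate
Conditions: LiBH(s-Bu)3 (1.5 equiv), THF, −78 °C; then H2O
Reagents that add atoms: none
Why: The bulky trialkylborohydride should avoid the axial path (blocked by the axial hydrogens at C1 and C5) and attack C3 from the equatorial side, giving the axial 3-alcohol (3S, trans to the C19 arm and the C10 methyl), while the β,β-disubstituted enoate is not reduced at −78 °C.

Step 10
Reactants: 14 methyl (3S,4R,5S,9R,10S,13E)-19-[(tert-butyldimethylsilyl)oxy]-3-hydroxylabda-7,13-dien-15-oate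
Product: 15 (3S,4R,5S,9R,10S,13E)-19-[(tert-butyldimethylsilyl)oxy]-3-hydroxylabda-7,13-dien-15-oic acid
Conditions: LiOH·H2O, THF/MeOH/H2O, 45 °C; then 1 M HCl to pH 4, 0 °C
Reagents that add atoms: lithium hydroxide, [Li+].[OH-]
Why: Saponification of the conjugated methyl ester before the acetate is in place avoids any later need to tell two esters apart, and the TBS ether and the hindered alcohol are stable to aqueous LiOH.

Step 11
Reactants: 15 (3S,4R,5S,9R,10S,13E)-19-[(tert-butyldimethylsilyl)oxy]-3-hydroxylabda-7,13-dien-15-oic acid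
Product: 16 (3S,4R,5S,9R,10S,13E)-3-acetoxy-19-[(tert-butyldimethylsilyl)oxy]labda-7,13-dien-15-oic acid
Conditions: Ac2O, DMAP, pyridine, CH2Cl2, rt → 40 °C; then aq. NaHCO3/THF, rt
Reagents that add atoms: acetic anhydride, CC(=O)OC(C)=O
Why: DMAP-catalysed acetylation should esterify the hindered axial 3-hydroxyl, and the mixed anhydride formed at the carboxylic acid is hydrolysed back during the bicarbonate work-up.

Step 12
Reactants: 16 (3S,4R,5S,9R,10S,13E)-3-acetoxy-19-[(tert-butyldimethylsilyl)oxy]labda-7,13-dien-15-oic acid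
Product: 17 (3S,4R,5S,9R,10S,13E)-3-acetoxy-19-hydroxylabda-7,13-dien-15-oic acid
Conditions: HF·pyridine, pyridine, THF, 0 °C → rt
Reagents that add atoms: none
Why: Buffered HF cleaves the primary TBS ether without touching the acetate, and acyl migration from O-3 to O-19 is not expected because the two oxygens are held anti (axial C3–O on one face, axial C4–C19 on the other).

**Compound list**

1 | prop-2-yn-1-ol | C#CCO | starting material
2 | 4-methyl-2,5-dihydro-1,2-oxamagnesole (cyclic alkenylmagnesium alkoxide) | CC1=C[Mg]OC1 | intermediate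
3 | (Z)-3-iodo-2-methylprop-2-en-1-ol | I/C=C(/C)CO | intermediate
4 | methyl (2E,6E)-3,7,11-trimethyldodeca-2,6,10-trienoate (methyl farnesoate) | COC(=O)/C=C(\C)CC/C=C(\C)CCC=C(C)C | starting material
5 | methyl (2E,6E,10E)-12-hydroxy-3,7,11-trimethyldodeca-2,6,10-trienoate | COC(=O)/C=C(\C)CC/C=C(\C)CC/C=C(\C)CO | intermediate
6 | methyl (2E,6E,10E)-3,7,11-trimethyl-12-oxododeca-2,6,10-trienoate | COC(=O)/C=C(\C)CC/C=C(\C)CC/C=C(\C)C=O | intermediate
7 | methyl (2E,6E,10E)-3,7,11-trimethyltrideca-2,6,10,12-tetraenoate | COC(=O)/C=C(\C)CC/C=C(\C)CC/C=C(\C)C=C | intermediate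
8 | methyl (2E,6E,10E)-13-(9-borabicyclo[3.3.1]nonan-9-yl)-3,7,11-trimethyltrideca-2,6,10-trienoate | COC(=O)/C=C(\C)CC/C=C(\C)CC/C=C(\C)CCB1C2CCCC1CCC2 | intermediate
9 | methyl (2E,6E,10E,14Z)-16-hydroxy-3,7,11,15-tetramethylhexadeca-2,6,10,14-tetraenoate | COC(=O)/C=C(\C)CC/C=C(\C)CC/C=C(\C)CC/C=C(/C)CO | intermediate
10 | methyl (2E,6E,10E)-13-[(2R,3S)-3-(hydroxymethyl)-3-methyloxiran-2-yl]-3,7,11-trimethyltrideca-2,6,10-trienoate | COC(=O)/C=C(\C)CC/C=C(\C)CC/C=C(\C)CC[C@H]1O[C@@]1(C)CO | intermediate
11 | methyl (2E,6E,10E)-13-[(2R,3S)-3-{[(tert-butyldimethylsilyl)oxy]methyl}-3-methyloxiran-2-yl]-3,7,11-trimethyltrideca-2,6,10-trienoate | COC(=O)/C=C(\C)CC/C=C(\C)CC/C=C(\C)CC[C@H]1O[C@@]1(C)CO[Si](C)(C)C(C)(C)C | intermediate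
12 | methyl (3R,4R,5S,9R,10S,13E)-19-[(tert-butyldimethylsilyl)oxy]-3-hydroxylabda-7,13-dien-15-oate (trans-decalin; 3-OH equatorial and CH2OTBS axial, both cis to the C10 methyl) | O[C@@H]1CC[C@]2(C)[C@H](CC=C(C)[C@H]2CC/C(C)=C/C(=O)OC)[C@]1(C)CO[Si](C)(C)C(C)(C)C | intermediate
13 | methyl (4R,5S,9R,10S,13E)-19-[(tert-butyldimethylsilyl)oxy]-3-oxolabda-7,13-dien-15-oate | O=C1CC[C@]2(C)[C@H](CC=C(C)[C@H]2CC/C(C)=C/C(=O)OC)[C@]1(C)CO[Si](C)(C)C(C)(C)C | intermediate
14 | methyl (3S,4R,5S,9R,10S,13E)-19-[(tert-butyldimethylsilyl)oxy]-3-hydroxylabda-7,13-dien-15-oate (3-OH axial, trans to the C10 methyl) | O[C@H]1CC[C@]2(C)[C@H](CC=C(C)[C@H]2CC/C(C)=C/C(=O)OC)[C@]1(C)CO[Si](C)(C)C(C)(C)C | intermediate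
15 | (3S,4R,5S,9R,10S,13E)-19-[(tert-butyldimethylsilyl)oxy]-3-hydroxylabda-7,13-dien-15-oic acid | O[C@H]1CC[C@]2(C)[C@H](CC=C(C)[C@H]2CC/C(C)=C/C(=O)O)[C@]1(C)CO[Si](C)(C)C(C)(C)C | intermediate
16 | (3S,4R,5S,9R,10S,13E)-3-acetoxy-19-[(tert-butyldimethylsilyl)oxy]labda-7,13-dien-15-oic acid | CC(=O)O[C@H]1CC[C@]2(C)[C@H](CC=C(C)[C@H]2CC/C(C)=C/C(=O)O)[C@]1(C)CO[Si](C)(C)C(C)(C)C | intermediate
17 | (3S,4R,5S,9R,10S,13E)-3-acetoxy-19-hydroxylabda-7,13-dien-15-oic acid | CC(=O)O[C@H]1CC[C@]2(C)[C@H](CC=C(C)[C@H]2CC/C(C)=C/C(=O)O)[C@]1(C)CO | target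

**Step count and risks**

Total step count: 12. Longest linear sequence: 11 steps (from 4 through steps 2–12 to 17; step 1 is a one-step side branch).

Steps most likely to fail:

1. Step 7 (key cyclization). The risk is unselective proton loss from the C8 cation (exocyclic C8=C17 olefin beside the wanted C7=C8 olefin). The electron-withdrawing CH2OTBS group on C4 may also slow the oxirane opening enough for hydride shift to a ketone or an interrupted cascade to compete. The fallback sets out from 11 and returns at 12, and no longer leaves the olefin position to kinetic termination. The cascade product is taken on as the olefin mixture, whose main contaminant is the exocyclic isomer methyl 19-[(tert-butyldimethylsilyl)oxy]-3-hydroxylabda-8(17),13E-dien-15-oate F1. The mixture is then treated in a separate step with a cobalt-hydride hydrogen-atom-transfer isomerization (Co(salen)Cl with salen = N,N'-bis(3,5-di-tert-butylsalicylidene)cyclohexane-1,2-diamine dianion, catalytic PhSiH3, benzene, rt). Hydrogen-atom addition to the 1,1-disubstituted alkene gives the tertiary C8 radical, and hydrogen is then removed from the less hindered C7, so the mixture should converge on 12; the trisubstituted and ester-conjugated alkenes should not react.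

2. Step 9 (ketone reduction). The risk is hydride delivery along the axial path, because the axial CH2OTBS arm on C4 crowds the equatorial approach, which would return the equatorial alcohol. The fallback sets out from 13 and returns at 14, and replaces steric control by hydroxyl-directed delivery. HF·pyridine (THF, 0 °C) removes the silyl group to give methyl (4R,5S,9R,10S,13E)-19-hydroxy-3-oxolabda-7,13-dien-15-oate F2. Me4NBH(OAc)3 (AcOH/MeCN, −20 °C) binds the C19 hydroxyl and delivers hydride intramolecularly to C3 from the face of the axial C19 arm, giving the anti 1,3-diol methyl (3S,4R,5S,9R,10S,13E)-3,19-dihydroxylabda-7,13-dien-15-oate F3. TBSCl (1 equiv) with imidazole at 0 °C then silylates only the primary hydroxyl and gives 14.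

3. Step 2 (allylic oxidation). The risk is oxidation at allylic positions of the internal C6=C7 alkene, over-oxidation and incomplete conversion. The fallback sets out from 4 and returns at 6, and builds the enal by cleavage and re-olefination. NBS in THF/H2O at 0 °C gives the terminal bromohydrin methyl (2E,6E)-10-bromo-11-hydroxy-3,7,11-trimethyldodeca-2,6-dienoate F4, selective for the most electron-rich terminal alkene. K2CO3 in MeOH closes it to methyl (2E,6E)-9-(3,3-dimethyloxiran-2-yl)-3,7-dimethylnona-2,6-dienoate F5. HIO4·2H2O in THF/Et2O cleaves this to methyl (2E,6E)-3,7-dimethyl-10-oxodeca-2,6-dienoate F6. An E-selective Wittig reaction with the stabilised ylide Ph3P=C(CH3)CHO (toluene, 80 °C) then gives 6.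

**Further compounds**

F1 | step 7 | methyl 19-[(tert-butyldimethylsilyl)oxy]-3-hydroxylabda-8(17),13E-dien-15-oate (exocyclic olefin isomer of 12, same configuration at C3, C4, C5, C9 and C10) | O[C@@H]1CC[C@]2(C)[C@H](CCC(=C)[C@H]2CC/C(C)=C/C(=O)OC)[C@]1(C)CO[Si](C)(C)C(C)(C)C
F2 | step 9 | methyl (4R,5S,9R,10S,13E)-19-hydroxy-3-oxolabda-7,13-dien-15-oate | O=C1CC[C@]2(C)[C@H](CC=C(C)[C@H]2CC/C(C)=C/C(=O)OC)[C@]1(C)CO
F3 | step 9 | methyl (3S,4R,5S,9R,10S,13E)-3,19-dihydroxylabda-7,13-dien-15-oate | O[C@H]1CC[C@]2(C)[C@H](CC=C(C)[C@H]2CC/C(C)=C/C(=O)OC)[C@]1(C)CO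
F4 | step 2 | methyl (2E,6E)-10-bromo-11-hydroxy-3,7,11-trimethyldodeca-2,6-dienoate (racemic) | COC(=O)/C=C(\C)CC/C=C(\C)CCC(Br)C(C)(C)O
F5 | step 2 | methyl (2E,6E)-9-(3,3-dimethyloxiran-2-yl)-3,7-dimethylnona-2,6-dienoate (racemic) | COC(=O)/C=C(\C)CC/C=C(\C)CCC1OC1(C)C
F6 | step 2 | methyl (2E,6E)-3,7-dimethyl-10-oxodeca-2,6-dienoate | COC(=O)/C=C(\C)CC/C=C(\C)CCC=O
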